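**Retrosynthetic overview**
1. 27 ⇒ seco-aldehyde 26. The only ring (the 10-membered carbocycle) is closed last, by C3–C4 bond formation between the C3 aldehyde and the (Z)-C4 alkenyl iodide (new catalyst-controlled Ni/Cr macrocyclisation, sets C3).
2. 26 ⇒ β-hydroxy (Z)-β-iodoenone 21. Evans–Tishchenko reduction with cinnamaldehyde sets C6 (1,3-anti) and places the cinnamate on C8; acetylation of C6 follows.
3. 21 ⇒ ynone 20 (hydroiodination sets the C4=C5 Z geometry) ⇒ Weinreb amide 17 + propynyl Grignard.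
4. 17 ⇒ Evans syn-aldol of isovaleryl oxazolidinone 3 with skipped enal 13 (sets C7 and C8).
5. 13 ⇒ (Z)-alkenyl iodide 9 (Stork–Zhao olefination sets the C1=C10 Z geometry) + oxirane.

Assumption: the SMILES is taken literally, i.e. both ring alkenes Z and (3R,6S,7R,8S) in germacrane numbering (C1=C10, C3–OH, C4=C5, C6–OAc, C7–iPr, C8–O-cinnamoyl); these atom labels are used below.
Assumption: in step 13 the (S)-configured ligand is taken to direct Si-face addition at C3 (giving 3R); if the sense proves opposite, its enantiomer is used.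

**Step 1**
Reactants: 1 (R)-4-benzyloxazolidin-2-one; 2 3-methylbutanoyl chloride
Product: 3 (R)-4-benzyl-3-(3-methylbutanoyl)oxazolidin-2-one
Conditions: Et3N, DMAP (cat.), CH2Cl2, 0 °C → rt
Reagents that add atoms: none
Why: DMAP-catalysed N-acylation of an oxazolidinone with an acid chloride is a routine auxiliary loading and touches no stereocentre.

**Step 2**
Reactants: 4 3-[(tert-butyldimethylsilyl)oxy]propanal; 5 ethyltriphenylphosphonium iodide
Product: 9 (Z)-tert-butyl[(4-iodopent-3-en-1-yl)oxy]dimethylsilane, via ethylidene ylide 6 (not isolated), via iodophosphonium iodide 7 (not isolated), via iodo ylide 8 (not isolated)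
Conditions: 5, n-BuLi, THF, 0 °C → rt; I2, −78 °C; NaHMDS, −20 °C; then 4, −78 °C
Reagents that add atoms: iodine, II
Why: Stork–Zhao–Wittig olefination with the α-iodoethylidene ylide gives 2-iodo-2-alkenes with iodine cis to the chain (Z, typically ≥10:1) under kinetic control at −78 °C, which fixes the C1=C10 geometry of the target.

**Step 3**
Reactants: 9 (Z)-tert-butyl[(4-iodopent-3-en-1-yl)oxy]dimethylsilane; 10 oxirane
Product: 12 (Z)-6-[(tert-butyldimethylsilyl)oxy]-3-methylhex-3-en-1-ol, via alkenyllithium 11 (not isolated)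
Conditions: t-BuLi (2.1 equiv), Et2O, −78 °C; then 10 (excess), −78 → 0 °C; H2O
Reagents that add atoms: none
Why: Iodine–lithium exchange with t-BuLi at −78 °C is stereoretentive for alkenyl iodides, and the alkenyllithium opens oxirane in an SN2 ring-opening to give the Z-trisubstituted homoallylic alcohol.

**Step 4**
Reactants: 12 (Z)-6-[(tert-butyldimethylsilyl)oxy]-3-methylhex-3-en-1-ol
Product: 13 (Z)-6-[(tert-butyldimethylsilyl)oxy]-3-methylhex-3-enal
Conditions: Dess–Martin periodinane, pyridine, CH2Cl2, 0 °C → rt; crude, used at once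
Reagents that add atoms: none
Why: Dess–Martin oxidation under pyridine-buffered conditions gives the β,γ-unsaturated aldehyde without migration of the alkene into conjugation.

**Step 5**
Reactants: 3 (R)-4-benzyl-3-(3-methylbutanoyl)oxazolidin-2-one; 13 (Z)-6-[(tert-butyldimethylsilyl)oxy]-3-methylhex-3-enal
Product: 16 (R)-4-benzyl-3-[(2R,3S,5Z)-8-[(tert-butyldimethylsilyl)oxy]-3-hydroxy-5-methyl-2-(propan-2-yl)oct-5-enoyl]oxazolidin-2-one, via Z-boron enolate 14 (not isolated), via boron aldolate 15 (not isolated)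
Conditions: 3, n-Bu2BOTf, Et3N, CH2Cl2, −78 → 0 °C; then 13, −78 → 0 °C; pH 7 buffer, MeOH, 30% H2O2, 0 °C
Reagents that add atoms: none
Why: Evans syn-aldol, in which the Z-boron enolate reacts through a Zimmerman–Traxler chair on the face away from the benzyl group of the (R)-auxiliary, setting C7 (R) and C8 (S) as the 2,3-syn pair (typically >20:1).

**Step 6**
Reactants: 16 (R)-4-benzyl-3-[(2R,3S,5Z)-8-[(tert-butyldimethylsilyl)oxy]-3-hydroxy-5-methyl-2-(propan-2-yl)oct-5-enoyl]oxazolidin-2-one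
Product: 17 (2R,3S,5Z)-8-[(tert-butyldimethylsilyl)oxy]-3-hydroxy-N-methoxy-N,5-dimethyl-2-(propan-2-yl)oct-5-enamide
Conditions: MeNH(OMe)·HCl, AlMe3, CH2Cl2, −20 → 0 °C; Rochelle salt
Reagents that add atoms: N,O-dimethylhydroxylamine hydrochloride, CNOC.Cl
Why: Weinreb transamidation with the aluminium amide, delivered through the C8 aluminium alkoxide, cleaves the auxiliary without epimerising C7.

**Step 7**
Reactants: 17 (2R,3S,5Z)-8-[(tert-butyldimethylsilyl)oxy]-3-hydroxy-N-methoxy-N,5-dimethyl-2-(propan-2-yl)oct-5-enamide; 18 prop-1-yn-1-ylmagnesium bromide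
Product: 20 (5R,6S,8Z)-11-[(tert-butyldimethylsilyl)oxy]-6-hydroxy-8-methyl-5-(propan-2-yl)undec-8-en-2-yn-4-one, via magnesium hemiaminal 19 (not isolated)
Conditions: 18 (3.5 equiv), THF, −20 → 0 °C; inverse quench into cold 0.5 M HCl
Reagents that add atoms: none
Why: Weinreb ketone synthesis, in which the alkynyl Grignard adds only once because chelate 19 survives until the acidic quench, which also protonates the released amine before it can add to the ynone.

**Step 8**
Reactants: 20 (5R,6S,8Z)-11-[(tert-butyldimethylsilyl)oxy]-6-hydroxy-8-methyl-5-(propan-2-yl)undec-8-en-2-yn-4-one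
Product: 21 (2Z,5R,6S,8Z)-11-[(tert-butyldimethylsilyl)oxy]-6-hydroxy-2-iodo-8-methyl-5-(propan-2-yl)undeca-2,8-dien-4-one
Conditions: NaI (2 equiv), AcOH (5 equiv), MeCN, rt, dark
Reagents that add atoms: sodium iodide, [Na+].[I-]
Why: Conjugate hydroiodination of the ynone (iodide attack at C4, then protonation of the allenol anti to iodine) gives the Z-β-iodoenone kinetically, setting the C4=C5 geometry with iodine cis to C6.

**Step 9**
Reactants: 21 (2Z,5R,6S,8Z)-11-[(tert-butyldimethylsilyl)oxy]-6-hydroxy-2-iodo-8-methyl-5-(propan-2-yl)undeca-2,8-dien-4-one; 22 (E)-cinnamaldehyde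
Product: 23 (2Z,4R,5S,6S,8Z)-11-[(tert-butyldimethylsilyl)oxy]-4-hydroxy-2-iodo-8-methyl-5-(propan-2-yl)undeca-2,8-dien-6-yl (2E)-3-phenylprop-2-enoate
Conditions: 22 (5 equiv), SmI2 (30 mol%), THF, −10 °C, dark
Reagents that add atoms: none
Why: Evans–Tishchenko reduction, in which the samarium-bound hemiacetal formed from the C8 hydroxyl and 22 transfers hydride intramolecularly to the C6 ketone through a chair-like six-membered transition state, setting C6 1,3-anti to C8 (typically >20:1) and leaving the cinnamate on C8 only.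

**Step 10**
Reactants: 23 (2Z,4R,5S,6S,8Z)-11-[(tert-butyldimethylsilyl)oxy]-4-hydroxy-2-iodo-8-methyl-5-(propan-2-yl)undeca-2,8-dien-6-yl (2E)-3-phenylprop-2-enoate
Product: 24 (2Z,4R,5R,6S,8Z)-4-(acetyloxy)-11-[(tert-butyldimethylsilyl)oxy]-2-iodo-8-methyl-5-(propan-2-yl)undeca-2,8-dien-6-yl (2E)-3-phenylprop-2-enoate
Conditions: Ac2O, pyridine, DMAP (cat.), CH2Cl2, 0 °C → rt
Reagents that add atoms: acetic anhydride, CC(=O)OC(C)=O
Why: DMAP-catalysed acetylation of the only free hydroxyl (C6) completes the differentiated diester without touching any stereocentre.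

**Step 11**
Reactants: 24 (2Z,4R,5R,6S,8Z)-4-(acetyloxy)-11-[(tert-butyldimethylsilyl)oxy]-2-iodo-8-methyl-5-(propan-2-yl)undeca-2,8-dien-6-yl (2E)-3-phenylprop-2-enoate
Product: 25 (2Z,4R,5R,6S,8Z)-4-(acetyloxy)-11-hydroxy-2-iodo-8-methyl-5-(propan-2-yl)undeca-2,8-dien-6-yl (2E)-3-phenylprop-2-enoate
Conditions: HF·pyridine, pyridine, THF, 0 °C → rt
Reagents that add atoms: none
Why: Fluoride-mediated desilylation of the primary TBS ether under buffered HF·pyridine leaves both esters and the alkenyl iodide untouched.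

**Step 12**
Reactants: 25 (2Z,4R,5R,6S,8Z)-4-(acetyloxy)-11-hydroxy-2-iodo-8-methyl-5-(propan-2-yl)undeca-2,8-dien-6-yl (2E)-3-phenylprop-2-enoate
Product: 26 (2Z,4R,5R,6S,8Z)-4-(acetyloxy)-2-iodo-8-methyl-11-oxo-5-(propan-2-yl)undeca-2,8-dien-6-yl (2E)-3-phenylprop-2-enoate
Conditions: Dess–Martin periodinane, pyridine, CH2Cl2, 0 °C; crude, used at once
Reagents that add atoms: none
Why: Dess–Martin oxidation under buffered conditions gives the skipped enal without conjugation of the C1=C10 alkene or loss of an acyl group.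

**Step 13**
Reactants: 26 (2Z,4R,5R,6S,8Z)-4-(acetyloxy)-2-iodo-8-methyl-11-oxo-5-(propan-2-yl)undeca-2,8-dien-6-yl (2E)-3-phenylprop-2-enoate
Product: 27 (1S,2R,3S,4Z,6R,8Z)-3-(acetyloxy)-6-hydroxy-5,9-dimethyl-2-(propan-2-yl)cyclodeca-4,8-dien-1-yl (2E)-3-phenylprop-2-enoate (CNP0284991.1)
Conditions: preformed Cr(III)–(S)-L* chloride complex (20 mol%; L* = 4-tert-butyl-2-(2-sulfonamidoaryl)oxazoline), NiCl2·neocuproine (5 mol%), Mn (4 equiv), Cp2ZrCl2 (1.5 equiv), LiCl (2 equiv), MeCN, rt; 26 added over 12 h (final 2 mM)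
Reagents that add atoms: none
Why: Proposed new method: a ligand-controlled, catalytic Ni/Cr alkenyl iodide–aldehyde coupling, used here for the first time to close a medium (10-membered) carbocycle and to set a ring carbinol under catalyst control; Ni(0) inserts into the C4–I bond with retention of the Z geometry, the alkenyl group passes to a Cr(III) centre carrying the chiral oxazoline–sulfonamide ligand, the C3 aldehyde binds the same chromium and is attacked on its Si face in a closed four-centre transition state (3R), and Cp2ZrCl2 strips the chromium alkoxide so that Mn(0) can return Cr(III) to Cr(II); the two Z alkenes act as turn elements that bring C3 and C4 together, slow addition keeps the labile skipped enal dilute, and the near-neutral medium spares the allylic acetate and the cinnamate; the closest known reaction type is the Nozaki–Hiyama–Kishi reaction, in its stoichiometric macrocyclising form and its intermolecular catalytic asymmetric form with sulfonamide ligands.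

**Compound list**
1 | (R)-4-benzyloxazolidin-2-one | O=C1N[C@H](Cc2ccccc2)CO1 | starting material
2 | 3-methylbutanoyl chloride | CC(C)CC(Cl)=O | starting material
3 | (R)-4-benzyl-3-(3-methylbutanoyl)oxazolidin-2-one | CC(C)CC(=O)N1[C@H](Cc2ccccc2)COC1=O | intermediate
4 | 3-[(tert-butyldimethylsilyl)oxy]propanal | CC(C)(C)[Si](C)(C)OCCC=O | starting material
5 | ethyltriphenylphosphonium iodide | CC[P+](c1ccccc1)(c1ccccc1)c1ccccc1.[I-] | starting material
6 | ethylidene(triphenyl)phosphorane (ethylidene ylide; not isolated) | CC=P(c1ccccc1)(c1ccccc1)c1ccccc1 | intermediate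
7 | (1-iodoethyl)triphenylphosphonium iodide (not isolated) | CC(I)[P+](c1ccccc1)(c1ccccc1)c1ccccc1.[I-] | intermediate
8 | (1-iodoethylidene)triphenylphosphorane (iodo ylide; not isolated) | CC(I)=P(c1ccccc1)(c1ccccc1)c1ccccc1 | intermediate
9 | (Z)-tert-butyl[(4-iodopent-3-en-1-yl)oxy]dimethylsilane | CC(C)(C)[Si](C)(C)OCC/C=C(/C)I | intermediate
10 | oxirane | C1CO1 | starting material
11 | (E)-{5-[(tert-butyldimethylsilyl)oxy]pent-2-en-2-yl}lithium (alkene geometry of 9 retained; not isolated) | CC(C)(C)[Si](C)(C)OCC/C=C(/C)[Li] | intermediate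
12 | (Z)-6-[(tert-butyldimethylsilyl)oxy]-3-methylhex-3-en-1-ol | CC(C)(C)[Si](C)(C)OCC/C=C(/C)CCO | intermediate
13 | (Z)-6-[(tert-butyldimethylsilyl)oxy]-3-methylhex-3-enal | CC(C)(C)[Si](C)(C)OCC/C=C(/C)CC=O | intermediate
14 | (Z)-dibutylboron enolate of 3 (not isolated) | CC(C)/C=C(\OB(CCCC)CCCC)N1[C@H](Cc2ccccc2)COC1=O | intermediate
15 | O-dibutylboryl aldolate of 16 (not isolated) | CC(C)(C)[Si](C)(C)OCC/C=C(/C)C[C@H](OB(CCCC)CCCC)[C@@H](C(C)C)C(=O)N1[C@H](Cc2ccccc2)COC1=O | intermediate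
16 | (R)-4-benzyl-3-[(2R,3S,5Z)-8-[(tert-butyldimethylsilyl)oxy]-3-hydroxy-5-methyl-2-(propan-2-yl)oct-5-enoyl]oxazolidin-2-one | CC(C)(C)[Si](C)(C)OCC/C=C(/C)C[C@H](O)[C@@H](C(C)C)C(=O)N1[C@H](Cc2ccccc2)COC1=O | intermediate
17 | (2R,3S,5Z)-8-[(tert-butyldimethylsilyl)oxy]-3-hydroxy-N-methoxy-N,5-dimethyl-2-(propan-2-yl)oct-5-enamide | CC(C)(C)[Si](C)(C)OCC/C=C(/C)C[C@H](O)[C@@H](C(C)C)C(=O)N(C)OC | intermediate
18 | prop-1-yn-1-ylmagnesium bromide | CC#C[Mg]Br | starting material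
19 | bis(bromomagnesium) salt of the hemiaminal adduct of 17 and 18 (not isolated) | CC(C)(C)[Si](C)(C)OCC/C=C(/C)C[C@H](O[Mg]Br)[C@@H](C(C)C)C(O[Mg]Br)(N(C)OC)C#CC | intermediate
20 | (5R,6S,8Z)-11-[(tert-butyldimethylsilyl)oxy]-6-hydroxy-8-methyl-5-(propan-2-yl)undec-8-en-2-yn-4-one | CC(C)(C)[Si](C)(C)OCC/C=C(/C)C[C@H](O)[C@@H](C(C)C)C(=O)C#CC | intermediate
21 | (2Z,5R,6S,8Z)-11-[(tert-butyldimethylsilyl)oxy]-6-hydroxy-2-iodo-8-methyl-5-(propan-2-yl)undeca-2,8-dien-4-one | CC(C)(C)[Si](C)(C)OCC/C=C(/C)C[C@H](O)[C@@H](C(C)C)C(=O)/C=C(/C)I | intermediate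
22 | (E)-cinnamaldehyde | O=C/C=C/c1ccccc1 | starting material
23 | (2Z,4R,5S,6S,8Z)-11-[(tert-butyldimethylsilyl)oxy]-4-hydroxy-2-iodo-8-methyl-5-(propan-2-yl)undeca-2,8-dien-6-yl (2E)-3-phenylprop-2-enoate | CC(C)(C)[Si](C)(C)OCC/C=C(/C)C[C@H](OC(=O)/C=C/c1ccccc1)[C@@H](C(C)C)[C@@H](O)/C=C(/C)I | intermediate
24 | (2Z,4R,5R,6S,8Z)-4-(acetyloxy)-11-[(tert-butyldimethylsilyl)oxy]-2-iodo-8-methyl-5-(propan-2-yl)undeca-2,8-dien-6-yl (2E)-3-phenylprop-2-enoate | CC(C)(C)[Si](C)(C)OCC/C=C(/C)C[C@H](OC(=O)/C=C/c1ccccc1)[C@@H](C(C)C)[C@@H](OC(C)=O)/C=C(/C)I | intermediate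
25 | (2Z,4R,5R,6S,8Z)-4-(acetyloxy)-11-hydroxy-2-iodo-8-methyl-5-(propan-2-yl)undeca-2,8-dien-6-yl (2E)-3-phenylprop-2-enoate | OCC/C=C(/C)C[C@H](OC(=O)/C=C/c1ccccc1)[C@@H](C(C)C)[C@@H](OC(C)=O)/C=C(/C)I | intermediate
26 | (2Z,4R,5R,6S,8Z)-4-(acetyloxy)-2-iodo-8-methyl-11-oxo-5-(propan-2-yl)undeca-2,8-dien-6-yl (2E)-3-phenylprop-2-enoate | O=CC/C=C(/C)C[C@H](OC(=O)/C=C/c1ccccc1)[C@@H](C(C)C)[C@@H](OC(C)=O)/C=C(/C)I | intermediate
27 | (1S,2R,3S,4Z,6R,8Z)-3-(acetyloxy)-6-hydroxy-5,9-dimethyl-2-(propan-2-yl)cyclodeca-4,8-dien-1-yl (2E)-3-phenylprop-2-enoate; (3R,6S,7R,8S)-6-acetoxy-8-cinnamoyloxygermacra-1(10)Z,4Z-dien-3-ol | CC(=O)O[C@H]1/C=C(/C)[C@H](O)C/C=C(/C)C[C@H](OC(=O)/C=C/c2ccccc2)[C@H]1C(C)C | target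

**Totals**
Total step count: 13. Longest linear sequence: 12 steps (steps 2–13, from 4); step 1 is a one-step side branch that joins at step 5.

**Three steps most likely to fail**

Step 13, the proposed new ring closure, may suffer from poor catalyst turnover, proto-deiodination or low face control at C3. The fallback uses known chemistry only. It sets out from 26, which is cyclised under classical stoichiometric Nozaki–Hiyama–Kishi conditions (CrCl2 6 equiv, NiCl2 1 mol%, DMSO/THF, 2 mM, rt) to 27 mixed with its C3-epimeric carbinol F1. The unseparated mixture is oxidised (Dess–Martin periodinane, NaHCO3) to the cyclodecadienone F2. Reagent-controlled 1,2-reduction ((S)-Me-CBS, catecholborane, toluene, −78 °C) then fixes 3R, so the fallback comes back to the route at 27.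

Step 9 is risky because cinnamaldehyde is an unusual hydride donor for the Evans–Tishchenko reduction, and the β-iodoenone may cyclise to a dihydropyranone or lose its Z geometry under Sm(III)/iodide. The fallback avoids any Tishchenko step. It sets out from 17, whose C8 hydroxyl is protected (4-methoxybenzyl trichloroacetimidate, cat. Sc(OTf)3) as the PMB ether F3. Addition of 18 gives the PMB-protected ynone F4. Noyori transfer hydrogenation ((R,R)-RuCl(TsDPEN)(p-cymene), i-PrOH) sets C6 under catalyst control in the propargylic alcohol F5. Hydroxyl-directed trans-hydroalumination and iodination (Red-Al, then I2) gives the (Z)-iodo allylic alcohol F6. Acetylation gives the acetate F7, DDQ removes the PMB group to give the C8 alcohol F8, and cinnamoyl chloride/DMAP esterifies C8, coming back to the route at 24.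

Step 8 is risky because the free β-hydroxyl can add to C4 to give a dihydropyranone, and acid/iodide can erode the Z geometry or the TBS ether. The fallback sets out from 20 and reverses the order of events. The Evans–Tishchenko reduction is run first on the ynone (22, SmI2 cat.) to give the propargylic alcohol cinnamate F9. Ruthenium-catalysed trans-hydrosilylation (Et3SiH, [Cp*Ru(MeCN)3]PF6) puts silicon on C4, distal to the free carbinol and anti to the new C5–H, giving the (Z)-alkenylsilane F10. Stereoretentive iododesilylation (N-iodosuccinimide, HFIP, 0 °C) then comes back to the route at 23.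

**Further compounds**
F1 | step 13 | (1S,2R,3S,4Z,6S,8Z)-3-(acetyloxy)-6-hydroxy-5,9-dimethyl-2-(propan-2-yl)cyclodeca-4,8-dien-1-yl (2E)-3-phenylprop-2-enoate (C3 epimer of 27) | CC(=O)O[C@H]1/C=C(/C)[C@@H](O)C/C=C(/C)C[C@H](OC(=O)/C=C/c2ccccc2)[C@H]1C(C)C
F2 | step 13 | (1S,2R,3S,4Z,8Z)-3-(acetyloxy)-5,9-dimethyl-6-oxo-2-(propan-2-yl)cyclodeca-4,8-dien-1-yl (2E)-3-phenylprop-2-enoate | CC(=O)O[C@H]1/C=C(/C)C(=O)C/C=C(/C)C[C@H](OC(=O)/C=C/c2ccccc2)[C@H]1C(C)C
F3 | step 9 | (2R,3S,5Z)-8-[(tert-butyldimethylsilyl)oxy]-N-methoxy-3-[(4-methoxyphenyl)methoxy]-N,5-dimethyl-2-(propan-2-yl)oct-5-enamide | CC(C)(C)[Si](C)(C)OCC/C=C(/C)C[C@H](OCc1ccc(OC)cc1)[C@@H](C(C)C)C(=O)N(C)OC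
F4 | step 9 | (5R,6S,8Z)-11-[(tert-butyldimethylsilyl)oxy]-6-[(4-methoxyphenyl)methoxy]-8-methyl-5-(propan-2-yl)undec-8-en-2-yn-4-one | CC(C)(C)[Si](C)(C)OCC/C=C(/C)C[C@H](OCc1ccc(OC)cc1)[C@@H](C(C)C)C(=O)C#CC
F5 | step 9 | (4R,5S,6S,8Z)-11-[(tert-butyldimethylsilyl)oxy]-6-[(4-methoxyphenyl)methoxy]-8-methyl-5-(propan-2-yl)undec-8-en-2-yn-4-ol | CC(C)(C)[Si](C)(C)OCC/C=C(/C)C[C@H](OCc1ccc(OC)cc1)[C@@H](C(C)C)[C@@H](O)C#CC
F6 | step 9 | (2Z,4R,5S,6S,8Z)-11-[(tert-butyldimethylsilyl)oxy]-2-iodo-6-[(4-methoxyphenyl)methoxy]-8-methyl-5-(propan-2-yl)undeca-2,8-dien-4-ol | CC(C)(C)[Si](C)(C)OCC/C=C(/C)C[C@H](OCc1ccc(OC)cc1)[C@@H](C(C)C)[C@@H](O)/C=C(/C)I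
F7 | step 9 | (2Z,4R,5R,6S,8Z)-11-[(tert-butyldimethylsilyl)oxy]-2-iodo-6-[(4-methoxyphenyl)methoxy]-8-methyl-5-(propan-2-yl)undeca-2,8-dien-4-yl acetate | CC(C)(C)[Si](C)(C)OCC/C=C(/C)C[C@H](OCc1ccc(OC)cc1)[C@@H](C(C)C)[C@@H](OC(C)=O)/C=C(/C)I
F8 | step 9 | (2Z,4R,5R,6S,8Z)-11-[(tert-butyldimethylsilyl)oxy]-6-hydroxy-2-iodo-8-methyl-5-(propan-2-yl)undeca-2,8-dien-4-yl acetate | CC(C)(C)[Si](C)(C)OCC/C=C(/C)C[C@H](O)[C@@H](C(C)C)[C@@H](OC(C)=O)/C=C(/C)I
F9 | step 8 | (4R,5S,6S,8Z)-11-[(tert-butyldimethylsilyl)oxy]-4-hydroxy-8-methyl-5-(propan-2-yl)undec-8-en-2-yn-6-yl (2E)-3-phenylprop-2-enoate | CC(C)(C)[Si](C)(C)OCC/C=C(/C)C[C@H](OC(=O)/C=C/c1ccccc1)[C@@H](C(C)C)[C@@H](O)C#CC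
F10 | step 8 | (2Z,4R,5S,6S,8Z)-11-[(tert-butyldimethylsilyl)oxy]-4-hydroxy-8-methyl-5-(propan-2-yl)-2-(triethylsilyl)undeca-2,8-dien-6-yl (2E)-3-phenylprop-2-enoate | CC(C)(C)[Si](C)(C)OCC/C=C(/C)C[C@H](OC(=O)/C=C/c1ccccc1)[C@@H](C(C)C)[C@@H](O)/C=C(/C)[Si](CC)(CC)CC
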